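Abbreviations: SEM = [2-(trimethylsilyl)ethoxy]methyl; Ts = 4-methylbenzenesulfonyl. Ring A = the 6-bromoindole, ring B = the imidazole, ring C = the unsubstituted indole.

## Analysis of the target

Nortopsentin B (18) is a 2,4-disubstituted 1H-imidazole (ring B). Its C2 carries a 6-bromoindol-3-yl group (ring A), its C4 carries an indol-3-yl group (ring C), and C5 is unsubstituted. There is no stereocenter and every ring is aromatic, so the problem is one of connectivity: two indoles that differ only by the bromine at C6 of ring A must be placed at defined positions of ring B. The sensitive points are the C6–Br bond (zerovalent palladium, halogen–metal exchange, hydrogenolysis), three acidic N–H groups, and the electron-rich C2 and C3 positions of the indoles. The free imidazole is tautomeric, so a protecting group on either ring-B nitrogen leads to the same target. The strategy rests on the fact that C4, C5, C6 and C7 of ring C bear only hydrogen. The carbons C3a to C7a of ring C can therefore come from a symmetric C6H4 aryne, while N1, C2 and C3 of ring C come from a tosylaminomethyl ketone already attached to imidazole C4. Ring A, for which an aryne would have two orientations, is bought intact with its bromine in place.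

## Retrosynthetic reasoning

**18 from 17.** The last operation only uncovers three N–H bonds. In 17 the imidazole N1 and the ring-A nitrogen carry SEM groups, and the ring-C nitrogen carries the tosyl group left by the annulation. All three are cleaved by fluoride, so one reagent finishes the synthesis and the C6–Br bond meets neither a reductant nor a transition metal.

**17 from 14 and 15.** Ring C is cut at N1–C7a and C3–C3a. The six benzo carbons go back to the aryne precursor 15; N1, C2 and C3 go back to the tosylaminomethyl ketone 14. The cut is made on ring C because its benzo ring is unsubstituted, so the aryne is symmetric and only one product can form. A bromine-bearing aryne would take the nitrogen at either end of its triple bond, which is why ring A is not made this way. Forward, the step must N-arylate the sulfonamide, close the five-membered ring onto the ketone (carbinol 16) and dehydrate to the indole.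

**14 from 12 and 13.** The C–N bond next to the ketone is cut. An activated α-chloro ketone (12) and the primary sulfonamide 13 join by simple substitution, which installs the nitrogen already carrying the sulfonyl group that the annulation requires.

**12 from 10.** The bond between the carbonyl carbon and CH2Cl is cut, so the ester 10 serves as the acyl donor toward a one-carbon carbenoid. This reaches the α-halo ketone in one operation through the tetrahedral adduct 11 and avoids a diazo ketone or a bromination in the presence of two electron-rich heterocycles.

**10 from 9, and 9 from 6 and 7.** After removal of the ring-B SEM group, the imidazole is cut at N1–C5 and N3–C4. The amidine 6 supplies N1–C2–N3 with ring A already on C2; the bromo keto ester 7 supplies C4 with its carboxyl carbon and C5 with its hydrogen. The 2,4-pattern is fixed by construction, and the hydroxyimidazoline 8 is the intermediate that aromatizes.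

**6 from 4, 4 from 3, 3 from 1.** The amidine carbon is the nitrile carbon of 4, and the nitrile is put on C3 of commercial 1 through the acyl intermediate 2. The ring-A nitrogen is protected with SEM at the nitrile stage. A carbamate there would be exposed to the amide base and to the carbenoid, and a sulfonyl group on a 3-cyanoindole is easily transferred to nucleophiles. The SEM group resists both reagents and leaves in the final fluoride step.

## Alternatives that were turned down

**Alternative 1:** Larock heteroannulation that builds ring A.
- Disconnection: N1–C2 and C3–C3a of ring A, back to 5-bromo-2-iodoaniline (A3) and the imidazolyl silylalkyne A2.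
- Forward key step: Pd(OAc)2 with LiCl and K2CO3 joins A3 and A2 to the 2-trimethylsilyl indole A1.
- For it: it is convergent, forms two bonds and a ring in one step, and the bulky silyl group reliably steers itself to C2 so that the imidazole ends at C3.
- Against it: zerovalent palladium is used hot in the presence of C–Br bonds in both A3 and A1. The iodide reacts first, but the bromide can follow as A1 accumulates. A2 already contains ring C on the imidazole, so ring C must be made by some other method first and the imidazole then alkynylated at C2. The C2 silyl group costs an extra removal step, and imidazole N3 next to the alkyne can bind palladium.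
- Comparison: Alternative 1 is stronger in convergence and in the breadth of the annulation for 2-silyl-3-arylindoles. The chosen route offers in its place a C–Br bond that never meets a transition metal, and a ring A that is simply bought as 1.

**Alternative 2:** Isocyanide anion cyclization that closes C2–C3 of ring C.
- Disconnection: C2–C3 of ring C, back to the ortho-isocyanobenzyl imidazole A5.
- Forward key step: LiN(iPr)2 removes a proton from the diarylmethane CH2, the carbanion adds to the isocyanide carbon, and tautomerization gives the N–H indole A4.
- For it: no transition metal, and ring C emerges with a free N–H. On that point it is stronger than the chosen route, which must later remove a tosyl group.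
- Against it: A5 needs an ortho-aminobenzyl group on imidazole C4, then formylation and dehydration. The C4–CH2 bond has no simple condensation route. The amide base can also metalate imidazole C5–H or the C2–H of the SEM-indole, or add to the isocyanide.
- Comparison: Alternative 2 makes one skeletal bond in its key step. The chosen step makes two under fluoride, from a ketone that comes directly from the imidazole ester, and the extra tosyl group leaves in the same operation as the SEM groups.

**Alternative 3:** Copper N-arylation that closes N1–C7a of ring A.
- Disconnection: N1–C7a of ring A, back to the primary enamine A7, which carries a 4-bromo-2-iodophenyl group and the imidazol-2-yl group on the same carbon.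
- Forward key step: CuI with N,N'-dimethylethylenediamine and K3PO4 couples the enamine nitrogen with the aryl iodide to give A6.
- For it: copper distinguishes iodide from bromide well and the conditions are mild. On halogen chemoselectivity it is as strong as the chosen route.
- Against it: A7 is a hydrolytically labile primary enamine that must have nitrogen cis to the iodoarene. Its carbon skeleton needs a C–C bond between the dihaloarene and a carbon on imidazole C2, followed by an aminomethylenation. All this effort builds a ring that is commercially available with the bromine in place.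
- Comparison: the chosen route spends its key step on ring C, the one ring where no halogen has to be placed, and reaches its precursor by condensation and substitution chemistry only.

Key step: step 8

Remark on the chemistry: SEM alkylation of 9 is assumed to go mainly to the nitrogen remote from the ester. The minor isomer would carry the same atoms to 18 after deprotection, so this point does not decide the route.

## Route

**Step 1**
Reactants: 1 6-bromo-1H-indole
Product: 3 6-bromo-1H-indole-3-carbonitrile, via N-chlorosulfonyl carboxamide 2 (not isolated)
Conditions: ClSO2NCO, MeCN, 0 °C; then DMF, 0 → 25 °C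
Reagents that add atoms: chlorosulfonyl isocyanate, O=C=NS(=O)(=O)Cl
Why: Electrophilic substitution at indole C3 by the isocyanate gives the N-chlorosulfonyl amide 2, which DMF converts to the nitrile with loss of chlorosulfonic acid (standard cyanation of indoles); the aryl bromide is a spectator.

**Step 2**
Reactants: 3 6-bromo-1H-indole-3-carbonitrile
Product: 4 6-bromo-1-SEM-indole-3-carbonitrile
Conditions: NaH, DMF, 0 °C; SEMCl, 0 → 25 °C
Reagents that add atoms: SEM chloride, C[Si](C)(C)CCOCCl
Why: The N–H of a 3-cyanoindole is acidic and its sodium salt is alkylated on nitrogen (N-alkylation of an indolide); SEM resists the amide base of step 3, the carbenoid of step 6 and fluoride at the moderate temperature of step 8.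

**Step 3**
Reactants: 4 6-bromo-1-SEM-indole-3-carbonitrile
Product: 6 6-bromo-1-SEM-indole-3-carboximidamide hydrochloride, via lithium bis(trimethylsilyl)amidinate 5 (not isolated)
Conditions: LiN(SiMe3)2, THF, 0 → 25 °C; then HCl, EtOH, 0 °C
Reagents that add atoms: LiN(SiMe3)2, [Li]N([Si](C)(C)C)[Si](C)(C)C; hydrogen chloride, Cl
Why: The silyl amide adds to the nitrile to give the silylated amidinate 5, and ethanolic HCl strips the silyl groups to the amidinium chloride (amidine synthesis from nitriles with LiN(SiMe3)2); the hindered base touches neither C–Br nor the SEM group.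

**Step 4**
Reactants: 6 6-bromo-1-SEM-indole-3-carboximidamide hydrochloride; 7 ethyl bromopyruvate
Product: 9 ethyl 2-(6-bromo-1-SEM-indol-3-yl)-1H-imidazole-4-carboxylate, via hydroxyimidazoline ester 8 (not isolated)
Conditions: KHCO3, THF/H2O, 65 °C, slow addition of 7; then AcOH, 90 °C
Reagents that add atoms: none
Why: Condensation of an amidine with an α-bromo ketone: one nitrogen displaces bromide, the other adds to the ketone to give hydroxyimidazoline 8, and warm AcOH dehydrates it to the aromatic imidazole; the amidine is symmetric, so only the 2,4-substituted ester can form.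

**Step 5**
Reactants: 9 ethyl 2-(6-bromo-1-SEM-indol-3-yl)-1H-imidazole-4-carboxylate
Product: 10 ethyl 2-(6-bromo-1-SEM-indol-3-yl)-1-SEM-imidazole-4-carboxylate
Conditions: NaH, THF, 0 °C; SEMCl, 0 → 25 °C
Reagents that add atoms: SEM chloride, C[Si](C)(C)CCOCCl
Why: N-alkylation of the imidazolide anion should favour the nitrogen remote from the ester for steric and electronic reasons; the last acidic N–H is capped before the organolithium and aryne steps.

**Step 6**
Reactants: 10 ethyl 2-(6-bromo-1-SEM-indol-3-yl)-1-SEM-imidazole-4-carboxylate
Product: 12 1-[2-(6-bromo-1-SEM-indol-3-yl)-1-SEM-imidazol-4-yl]-2-chloroethanone, via lithium hemiketal 11 (not isolated)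
Conditions: ICH2Cl, MeLi·LiBr, THF/Et2O, −78 °C; AcOH, −78 → 0 °C
Reagents that add atoms: chloroiodomethane, ClCI
Why: LiCH2Cl, formed in the presence of the ester by I/Li exchange, adds once to the ester carbonyl, and the lithium hemiketal 11, held by chelation to N3, should persist at −78 °C until the acid quench releases the chloromethyl ketone (homologation of esters with a chloromethyl carbenoid); MeLi is consumed by the iodide far faster than it attacks C–Br or the ester.

**Step 7**
Reactants: 12 1-[2-(6-bromo-1-SEM-indol-3-yl)-1-SEM-imidazol-4-yl]-2-chloroethanone; 13 4-methylbenzenesulfonamide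
Product: 14 N-{2-[2-(6-bromo-1-SEM-indol-3-yl)-1-SEM-imidazol-4-yl]-2-oxoethyl}-4-methylbenzenesulfonamide
Conditions: 13 (3 equiv), K2CO3, NaI (cat.), acetone, 25 → 40 °C
Reagents that add atoms: none
Why: SN2 displacement at the activated α-keto carbon by the sulfonamide anion, helped by halide exchange with NaI; the excess of 13 suppresses a second alkylation of the product.

**Step 8**
Reactants: 14 N-{2-[2-(6-bromo-1-SEM-indol-3-yl)-1-SEM-imidazol-4-yl]-2-oxoethyl}-4-methylbenzenesulfonamide; 15 2-(trimethylsilyl)phenyl trifluoromethanesulfonate
Product: 17 2-(6-bromo-1-SEM-indol-3-yl)-1-SEM-4-(1-tosylindol-3-yl)imidazole, via 3-hydroxyindoline 16 (not isolated)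
Conditions: 15 (1.5 equiv), CsF (3 equiv), MeCN, 25 → 50 °C; filter; then Burgess reagent, THF, 50 °C
Reagents that add atoms: none
Why: Fluoride attacks silicon of 15 and triflate leaves, releasing the aryne slowly; the sulfonamide N–H of 14, the most acidic site, is deprotonated and its nitrogen adds to the aryne to give an ortho aryl anion (N1–C7a). This anion attacks the ketone five atoms away in a 5-exo-trig closure (C3–C3a), and proton transfer gives the 3-hydroxyindoline 16, whose carbinol center is racemic and is erased in the next event. Burgess reagent then removes the tertiary hydroxyl and a C2 hydrogen by syn elimination, driven by indole aromaticity, so 17 has no stereocenter. The closest known reaction type is the aryne annulation of N-sulfonyl and N-aryl α-amino ketones to indoles by N-arylation, carbonyl addition and dehydration. N-arylation must beat C-arylation of the enolizable CH2, which the more acidic N–H and its unhindered anion secure. Imidazole N3 must stay out, and it lies between the C2 indolyl and the electron-withdrawing C4 acyl group, while both other nitrogens carry SEM. Ring closure must outrun protonation of the aryl anion, which the five-membered transition state and the electrophilic heteroaryl ketone favour. Orientation is not an issue because the aryne is symmetric, and the C6–Br bond meets no metal.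

**Step 9**
Reactants: 17 2-(6-bromo-1-SEM-indol-3-yl)-1-SEM-4-(1-tosylindol-3-yl)imidazole
Product: 18 nortopsentin B, 6-bromo-3-[4-(1H-indol-3-yl)-1H-imidazol-2-yl]-1H-indole
Conditions: Bu4NF (excess), ethylenediamine, THF, 65 °C
Reagents that add atoms: none
Why: Fluoride attacks silicon of both SEM groups (fragmentation to fluorotrimethylsilane, ethene and an N-hydroxymethyl group whose formaldehyde is taken up by ethylenediamine) and the sulfur of the indole N-tosyl group (fluoride desulfonylation of N-sulfonylindoles); the aryl bromide and the three heteroaromatic rings are inert to these conditions.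

## Compound list

1 | 6-bromo-1H-indole | Brc1ccc2cc[nH]c2c1 | starting material
2 | 6-bromo-N-(chlorosulfonyl)-1H-indole-3-carboxamide | O=C(NS(=O)(=O)Cl)c1c[nH]c2cc(Br)ccc12 | intermediate
3 | 6-bromo-1H-indole-3-carbonitrile | N#Cc1c[nH]c2cc(Br)ccc12 | intermediate
4 | 6-bromo-1-SEM-indole-3-carbonitrile | N#Cc1cn(COCC[Si](C)(C)C)c2cc(Br)ccc12 | intermediate
5 | lithium N,N'-bis(trimethylsilyl)-6-bromo-1-SEM-indole-3-carboximidamide | [Li]N(C(=N[Si](C)(C)C)c1cn(COCC[Si](C)(C)C)c2cc(Br)ccc12)[Si](C)(C)C | intermediate
6 | 6-bromo-1-SEM-indole-3-carboximidamide hydrochloride | Cl.N=C(N)c1cn(COCC[Si](C)(C)C)c2cc(Br)ccc12 | intermediate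
7 | ethyl bromopyruvate | CCOC(=O)C(=O)CBr | starting material
8 | ethyl 2-(6-bromo-1-SEM-indol-3-yl)-4-hydroxy-4,5-dihydro-1H-imidazole-4-carboxylate (racemic) | CCOC(=O)C1(O)CNC(-c2cn(COCC[Si](C)(C)C)c3cc(Br)ccc23)=N1 | intermediate
9 | ethyl 2-(6-bromo-1-SEM-indol-3-yl)-1H-imidazole-4-carboxylate | CCOC(=O)c1c[nH]c(-c2cn(COCC[Si](C)(C)C)c3cc(Br)ccc23)n1 | intermediate
10 | ethyl 2-(6-bromo-1-SEM-indol-3-yl)-1-SEM-imidazole-4-carboxylate | CCOC(=O)c1cn(COCC[Si](C)(C)C)c(-c2cn(COCC[Si](C)(C)C)c3cc(Br)ccc23)n1 | intermediate
11 | lithium hemiketal from 10 and LiCH2Cl (racemic) | [Li]OC(CCl)(OCC)c1cn(COCC[Si](C)(C)C)c(-c2cn(COCC[Si](C)(C)C)c3cc(Br)ccc23)n1 | intermediate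
12 | 1-[2-(6-bromo-1-SEM-indol-3-yl)-1-SEM-imidazol-4-yl]-2-chloroethanone | O=C(CCl)c1cn(COCC[Si](C)(C)C)c(-c2cn(COCC[Si](C)(C)C)c3cc(Br)ccc23)n1 | intermediate
13 | 4-methylbenzenesulfonamide | Cc1ccc(S(N)(=O)=O)cc1 | starting material
14 | N-{2-[2-(6-bromo-1-SEM-indol-3-yl)-1-SEM-imidazol-4-yl]-2-oxoethyl}-4-methylbenzenesulfonamide | O=C(CNS(=O)(=O)c1ccc(C)cc1)c1cn(COCC[Si](C)(C)C)c(-c2cn(COCC[Si](C)(C)C)c3cc(Br)ccc23)n1 | intermediate
15 | 2-(trimethylsilyl)phenyl trifluoromethanesulfonate | C[Si](C)(C)c1ccccc1OS(=O)(=O)C(F)(F)F | starting material
16 | 3-[2-(6-bromo-1-SEM-indol-3-yl)-1-SEM-imidazol-4-yl]-1-tosyl-2,3-dihydro-1H-indol-3-ol (racemic) | OC1(c2cn(COCC[Si](C)(C)C)c(-c3cn(COCC[Si](C)(C)C)c4cc(Br)ccc34)n2)CN(S(=O)(=O)c2ccc(C)cc2)c2ccccc21 | intermediate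
17 | 2-(6-bromo-1-SEM-indol-3-yl)-1-SEM-4-(1-tosylindol-3-yl)imidazole | Brc1ccc2c(-c3nc(-c4cn(S(=O)(=O)c5ccc(C)cc5)c5ccccc45)cn3COCC[Si](C)(C)C)cn(COCC[Si](C)(C)C)c2c1 | intermediate
18 | nortopsentin B | Brc1ccc2c(-c3nc(-c4c[nH]c5ccccc45)c[nH]3)c[nH]c2c1 | target

## Step count and risk

Total: 9 steps. Longest linear sequence: 9 steps from 1; compounds 7, 13 and 15 are bought.

**Step 8 (key step).** The most likely failure is protonation of the aryl anion, by MeCN or by unreacted N–H, before it reaches the ketone, so that N-arylation occurs without ring closure. Arylation at the α-carbon, or at imidazole N3 by excess aryne, is the second risk. The fallback sets out from 12 and returns at 16. 2-Iodoaniline is tosylated to N-(2-iodophenyl)-4-methylbenzenesulfonamide F1, whose anion (K2CO3, DMF) alkylates 12 to the N-(2-iodophenyl)-N-tosyl aminomethyl ketone F2. Iodine–magnesium exchange with iPrMgCl·LiCl at −40 °C, which leaves C–Br alone, gives the arylmagnesium chloride F3. F3 adds to the neighbouring ketone and gives 16 after work-up, and the Burgess dehydration of step 8 then gives 17. In this fallback N1–C7a is bought and C3–C3a is made by an organomagnesium addition in place of the aryne.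

**Step 4.** The most likely failure is unproductive attack of the amidine on the ester or on the very electrophilic keto group of 7, or hydrolysis of 7 in the aqueous base before N-alkylation, leaving ring closure incomplete. The fallback sets out from 1 and returns at 10. Iodination of 1 at C3 (I2, KOH, DMF) gives 6-bromo-3-iodo-1H-indole F4, and SEM protection gives 6-bromo-3-iodo-1-SEM-indole F5. Commercial ethyl 2-bromo-1H-imidazole-4-carboxylate is SEM-protected to ethyl 2-bromo-1-SEM-imidazole-4-carboxylate F6. Br/Mg exchange (iPrMgCl·LiCl, −40 °C) and ZnCl2 convert F6 into the imidazol-2-ylzinc chloride F7. Negishi coupling of F7 with F5 under Pd(PPh3)4 gives 10, since zerovalent palladium inserts into C–I well before C–Br.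

**Step 6.** The most likely failure is early collapse of 11 followed by a second carbenoid addition, or methyl addition by MeLi if the exchange lags. The fallback sets out from 10 and returns at 12. Acylation of dimethylsulfoxonium methylide (Me3S(O)I, KOtBu, THF, reflux) by the ester gives the β-keto sulfoxonium ylide F8. HCl with LiCl in THF at 65 °C protonates F8, and chloride displaces dimethyl sulfoxide to give 12. This avoids organolithium and cryogenic carbenoid chemistry.

**Step 7.** The most likely failure is double alkylation of the primary sulfonamide, because the product anion is also a nucleophile. The fallback sets out from 12 and returns at 14. tert-Butyl N-tosylcarbamate with K2CO3 in DMF can be alkylated only once and gives the N-Boc-N-tosyl aminomethyl ketone F9. Brief treatment with CF3CO2H in CH2Cl2 at 0 °C removes the carbamate and gives 14.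

**Step 9.** The most likely failure is incomplete loss of the indole SEM group, stalling at N-hydroxymethyl stages while the tosyl group leaves readily. The fallback sets out from 17 and returns at 18. CF3CO2H in CH2Cl2 cleaves both SEM groups to the bis(N-hydroxymethyl) N-tosyl compound F10, with the tosyl group still tempering ring C toward formaldehyde equivalents. KOH in MeOH/THF/H2O at 60 °C then expels formaldehyde from both N–CH2OH groups and hydrolyses the sulfonamide to give 18.

## Further compounds

F1 | step 8 | N-(2-iodophenyl)-4-methylbenzenesulfonamide | Cc1ccc(S(=O)(=O)Nc2ccccc2I)cc1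
F2 | step 8 | N-{2-[2-(6-bromo-1-SEM-indol-3-yl)-1-SEM-imidazol-4-yl]-2-oxoethyl}-N-(2-iodophenyl)-4-methylbenzenesulfonamide | O=C(CN(c1ccccc1I)S(=O)(=O)c1ccc(C)cc1)c1cn(COCC[Si](C)(C)C)c(-c2cn(COCC[Si](C)(C)C)c3cc(Br)ccc23)n1
F3 | step 8 | arylmagnesium chloride formed from F2 by I/Mg exchange | O=C(CN(c1ccccc1[Mg]Cl)S(=O)(=O)c1ccc(C)cc1)c1cn(COCC[Si](C)(C)C)c(-c2cn(COCC[Si](C)(C)C)c3cc(Br)ccc23)n1
F4 | step 4 | 6-bromo-3-iodo-1H-indole | Brc1ccc2c(I)c[nH]c2c1
F5 | step 4 | 6-bromo-3-iodo-1-SEM-indole | Brc1ccc2c(I)cn(COCC[Si](C)(C)C)c2c1
F6 | step 4 | ethyl 2-bromo-1-SEM-imidazole-4-carboxylate | CCOC(=O)c1cn(COCC[Si](C)(C)C)c(Br)n1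
F7 | step 4 | [4-(ethoxycarbonyl)-1-SEM-imidazol-2-yl]zinc chloride | CCOC(=O)c1cn(COCC[Si](C)(C)C)c([Zn]Cl)n1
F8 | step 6 | dimethylsulfoxonium 2-[2-(6-bromo-1-SEM-indol-3-yl)-1-SEM-imidazol-4-yl]-2-oxoethylide | C[S+](C)(=O)[CH-]C(=O)c1cn(COCC[Si](C)(C)C)c(-c2cn(COCC[Si](C)(C)C)c3cc(Br)ccc23)n1
F9 | step 7 | tert-butyl N-{2-[2-(6-bromo-1-SEM-indol-3-yl)-1-SEM-imidazol-4-yl]-2-oxoethyl}-N-tosylcarbamate | CC(C)(C)OC(=O)N(CC(=O)c1cn(COCC[Si](C)(C)C)c(-c2cn(COCC[Si](C)(C)C)c3cc(Br)ccc23)n1)S(=O)(=O)c1ccc(C)cc1
F10 | step 9 | {6-bromo-3-[1-(hydroxymethyl)-4-(1-tosylindol-3-yl)imidazol-2-yl]indol-1-yl}methanol | OCn1cc(-c2nc(-c3cn(S(=O)(=O)c4ccc(C)cc4)c4ccccc34)cn2CO)c2ccc(Br)cc21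
A1 | alternative 1 | 2-trimethylsilyl bis-SEM nortopsentin B (SEM on imidazole N1 and on the ring-C nitrogen) | C[Si](C)(C)c1[nH]c2cc(Br)ccc2c1-c1nc(-c2cn(COCC[Si](C)(C)C)c3ccccc23)cn1COCC[Si](C)(C)C
A2 | alternative 1 | 1-SEM-4-(1-SEM-indol-3-yl)-2-[(trimethylsilyl)ethynyl]imidazole | C[Si](C)(C)C#Cc1nc(-c2cn(COCC[Si](C)(C)C)c3ccccc23)cn1COCC[Si](C)(C)C
A3 | alternative 1 | 5-bromo-2-iodoaniline | Nc1cc(Br)ccc1I
A4 | alternative 2 | bis-SEM nortopsentin B (SEM on imidazole N1 and on the ring-A nitrogen) | Brc1ccc2c(-c3nc(-c4c[nH]c5ccccc45)cn3COCC[Si](C)(C)C)cn(COCC[Si](C)(C)C)c2c1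
A5 | alternative 2 | 2-(6-bromo-1-SEM-indol-3-yl)-4-(2-isocyanobenzyl)-1-SEM-imidazole | [C-]#[N+]c1ccccc1Cc1cn(COCC[Si](C)(C)C)c(-c2cn(COCC[Si](C)(C)C)c3cc(Br)ccc23)n1
A6 | alternative 3 | bis-SEM nortopsentin B (SEM on imidazole N1 and on the ring-C nitrogen) | Brc1ccc2c(-c3nc(-c4cn(COCC[Si](C)(C)C)c5ccccc45)cn3COCC[Si](C)(C)C)c[nH]c2c1
A7 | alternative 3 | 2-(4-bromo-2-iodophenyl)-2-[1-SEM-4-(1-SEM-indol-3-yl)imidazol-2-yl]ethenamine, nitrogen cis to the iodoarene | N/C=C(/c1nc(-c2cn(COCC[Si](C)(C)C)c3ccccc23)cn1COCC[Si](C)(C)C)c1ccc(Br)cc1I
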